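**Assumptions**
- The absolute configuration is exactly that of the given SMILES, which is (2S,3R,4R) on the tetrahydrofuran (THF) ring.
- (R)-5-Oxotetrahydrofuran-3-carboxylic acid (1) is taken to be available as a single enantiomer. If it is not, the racemic acid can be resolved as a chiral-amine salt.
- 3,4-Dimethoxyphenylmagnesium bromide (8) is taken to be available as a THF solution. It can also be made from 4-bromoveratrole and Mg.

**Retrosynthetic overview**
1. The aryl ketone and the free CH2OH both come from opening a cis-fused THF/γ-lactone (Weinreb amidation, then ArMgBr). The lactone also locks the 3,4-cis relationship.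
2. The THF ring (O–C7 bond) comes from acid-mediated 5-exo cyclodehydration of a primary alcohol onto the benzylic cation of a diol-lactone.
3. That diol-lactone comes from LiBH4 reduction and relactonization of the trans-aldol adduct of (R)-5-oxotetrahydrofuran-3-carboxylic acid with 3,4,5-trimethoxybenzaldehyde.
4. Ring order: the commercial butyrolactone A, then a new butyrolactone B (translactonization), then the THF ring, then lactone B is opened in the last two steps.

**Step 1**
Reactants: 1 (R)-5-oxotetrahydrofuran-3-carboxylic acid; 2 3,4,5-trimethoxybenzaldehyde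
Product: 3 (3R,4S)-4-[(S)-hydroxy(3,4,5-trimethoxyphenyl)methyl]-5-oxooxolane-3-carboxylic acid
Conditions: LDA (2.2 equiv), THF, –78 °C; then 2, –78 °C, 2 h; AcOH quench at –78 °C
Reagents that add atoms: none
Why: This is a lactone-dianion aldol reaction. The lactone enolate attacks the aldehyde anti to the β-CO2Li group, which sets C8 trans to the carboxylate. The carbinol C7 forms as an epimer mixture. That is acceptable because C7 is ionized and reset in step 3. Only the needed (S) epimer is drawn.

**Step 2**
Reactant: 3
Product: 4 (3R,4R)-3-(hydroxymethyl)-4-[(S)-hydroxy(3,4,5-trimethoxyphenyl)methyl]oxolan-2-one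
Conditions: i) LiBH4 (4 equiv), THF, 0 °C → rt; ii) 1 M HCl, then cat. TsOH, CH2Cl2, rt
Reagents that add atoms: none
Why: LiBH4 reduces the lactone but not the lithium carboxylate, giving a triol-acid that is not isolated. Acid then closes a new γ-lactone onto the primary C9–OH (translactonization). This frees the C9′–OH and makes the C9/C7′ pair a lactone. No stereocenter is touched, because no C–H next to a carbonyl is deprotonated.

**Step 3**
Reactant: 4
Product: 5 (3aR,4S,6aR)-4-(3,4,5-trimethoxyphenyl)tetrahydro-1H,3H-furo[3,4-c]furan-1-one
Conditions: TsOH·H2O (20 mol %), toluene, 80 °C, 4 Å MS, 0.02 M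
Reagents that add atoms: none
Why: This is an SN1-type dehydrative etherification. Both C7 epimers of 4 ionize to the same electron-rich benzylic cation. The primary C9′–OH closes 5-exo, and the cis-fused lactone forces cis ring fusion. The aryl group prefers the convex (exo) face, trans to C9, which sets C7 as S. The minor endo epimer is removed by chromatography.

**Step 4**
Reactants: 5; 6 N,O-dimethylhydroxylamine hydrochloride
Product: 7 (2S,3R,4R)-3-(hydroxymethyl)-N-methoxy-N-methyl-2-(3,4,5-trimethoxyphenyl)oxolane-4-carboxamide
Conditions: 6 (2.5 equiv), i-PrMgCl (5 equiv), THF, –20 → 0 °C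
Reagents that add atoms: N,O-dimethylhydroxylamine hydrochloride, CNOC.Cl
Why: This is Weinreb amidation by lactone ring opening. The magnesium amide attacks the lactone C=O and releases the C9 primary alcohol. The C8′ α-H is not acidic enough to epimerize under these conditions, so all three stereocenters are retained.

**Step 5**
Reactants: 7; 8 3,4-dimethoxyphenylmagnesium bromide
Product: 9 Magnone B
Conditions: 8 (3.5 equiv), THF, 0 °C → rt, 3 h; sat. aq. NH4Cl
Reagents that add atoms: 3,4-dimethoxyphenylmagnesium bromide, COc1ccc([Mg]Br)cc1OC
Why: This is a Weinreb ketone synthesis. The stable chelated tetrahedral intermediate prevents over-addition, and the extra Grignard simply deprotonates the free OH. No stereocenter is changed.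

**Compound list**
1 | (3R)-5-oxooxolane-3-carboxylic acid | OC(=O)[C@H]1COC(=O)C1 | starting material
2 | 3,4,5-trimethoxybenzaldehyde | COc1cc(C=O)cc(OC)c1OC | starting material
3 | (3R,4S)-4-[(S)-hydroxy(3,4,5-trimethoxyphenyl)methyl]-5-oxooxolane-3-carboxylic acid | OC(=O)[C@H]1COC(=O)[C@@H]1[C@H](O)c1cc(OC)c(OC)c(OC)c1 | intermediate
4 | (3R,4R)-3-(hydroxymethyl)-4-[(S)-hydroxy(3,4,5-trimethoxyphenyl)methyl]oxolan-2-one | O=C1OC[C@H]([C@H](O)c2cc(OC)c(OC)c(OC)c2)[C@@H]1CO | intermediate
5 | (3aR,4S,6aR)-4-(3,4,5-trimethoxyphenyl)tetrahydro-1H,3H-furo[3,4-c]furan-1-one | O=C1OC[C@H]2[C@@H]1CO[C@@H]2c1cc(OC)c(OC)c(OC)c1 | intermediate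
6 | N,O-dimethylhydroxylamine hydrochloride | CNOC.Cl | starting material
7 | (2S,3R,4R)-3-(hydroxymethyl)-N-methoxy-N-methyl-2-(3,4,5-trimethoxyphenyl)oxolane-4-carboxamide | CON(C)C(=O)[C@H]1CO[C@H](c2cc(OC)c(OC)c(OC)c2)[C@H]1CO | intermediate
8 | 3,4-dimethoxyphenylmagnesium bromide | COc1ccc([Mg]Br)cc1OC | starting material
9 | Magnone B, (3,4-dimethoxyphenyl)[(3R,4R,5S)-4-(hydroxymethyl)-5-(3,4,5-trimethoxyphenyl)oxolan-3-yl]methanone | COc1ccc(C(=O)[C@H]2CO[C@H](c3cc(OC)c(OC)c(OC)c3)[C@H]2CO)cc1OC | target

**Totals:** 5 steps; longest linear sequence 5 steps.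

**Three steps most likely to fail**
1. **Step 1 (dianion aldol).** The dianion may form in low yield or the adduct may undergo retro-aldol. The C7 epimer ratio is also uncontrolled. Lactone enolates usually favor the anti adduct, and the needed epimer is syn.
   - Fallback: use an Evans boron syn-aldol instead. Start from an N-acyl oxazolidinone of a C8′-defined 2-(silyloxymethyl)succinate with a Weinreb-amide end. This fixes C7/C8 syn directly, and desilylation lactonizes to the same type of intermediate.
2. **Step 3 (cyclodehydration).** The deactivated 3,4,5-trimethoxybenzylic alcohol may eliminate to the benzylidene lactone, or the exo:endo ratio may be poor.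
   - Fallback: separate the aldol epimers and close the ring by Mitsunobu SN2 at the primary C9′ carbon (DIAD, PPh3). This retains C7 and replaces SN1 ionization with SN2.
3. **Steps 4–5 (Weinreb opening, then ArMgBr).** The bicyclic lactone may be sluggish to open, or C8′ may epimerize or eliminate β-alkoxide.
   - Fallback: reduce lactone 5 with DIBAL to the lactol, add ArMgBr to give the diol, then oxidize the electron-rich secondary benzylic alcohol selectively with MnO2. The primary CH2OH is untouched.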